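The plan rests on disconnecting the pyran ring at O1–C8a. In the flavan half, C8a carries the ring oxygen and its neighbour C8 on the central benzene ring carries the spiro carbon; an aryne across C8–C8a serves both atoms at once. In the key step a 2-fluoroaryl syn-diol monoether is lithiated at C8, loses LiF, and its C2 alkoxide adds to C8a, closing the pyran ring with retention at C2 (hence 2,3-cis), while the carbanion that emerges at C8 is iodinated. The iodide then receives a diazoketone; carbenoid C–H insertion into the O7 benzyl ether and an invertive spiro-etherification complete the spirobenzofuranone.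

Key step: step 6

Remark (atom labels): the text uses chromane (flavan) numbering O1, C2, C3, C4, C4a, C5–C8, C8a. The two sp3 carbons of the later dihydrofuran are called C(α) (aryl-bearing, on O7) and C(spiro) (on C8). Systematic names of the tricyclic compounds use furo[2,3-h]chromene locants (C(α) = C8, C(spiro) = C9; 8' and 9' in the spiro names).

Remark (assumption): the sense of induction of Rh2(R-PTTL)4 in step 10 is assumed by analogy with insertions of aryldiazoacetates into ortho benzyloxy groups; if it proves opposite, Rh2(S-PTTL)4 is used instead.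

Remark (stoichiometry): where one reagent is taken up more than once (two molecules of 2 in step 1, three silyl groups in step 7), each molecule that ends up in the product is counted separately on the reagent line.

Step 1
Reactants: 1 5-fluorobenzene-1,3-diol; 2 1-(benzyloxy)-4-(chloromethyl)benzene
Product: 3 1-fluoro-3,5-bis{[4-(benzyloxy)benzyl]oxy}benzene
Conditions: 2 (2.2 equiv in all), K2CO3, DMF, 60 °C
Reagents that add atoms: 1-(benzyloxy)-4-(chloromethyl)benzene (the second equivalent of 2, taken up by the second phenol), ClCc1ccc(OCc2ccccc2)cc1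
Why: Twofold Williamson ether synthesis, in which each phenol of the symmetrical resorcinol takes up one molecule of 2, should give a mirror-symmetric ether whose two C–H positions between F and O are equivalent, and it places on the future O7 the benzylic CH2 that later becomes C(α).

Step 2
Reactants: 3 1-fluoro-3,5-bis{[4-(benzyloxy)benzyl]oxy}benzene; 4 methyl (2R)-oxirane-2-carboxylate
Product: 7 methyl (2R)-3-(2-fluoro-4,6-bis{[4-(benzyloxy)benzyl]oxy}phenyl)-2-hydroxypropanoate, via aryllithium 5 (not isolated), via arylmagnesium bromide 6 (not isolated)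
Conditions: s-BuLi, TMEDA, THF, −78 °C; MgBr2·OEt2; then CuBr·SMe2 (10 mol %), 4, −40 → −20 °C; H2O
Reagents that add atoms: none
Why: Directed ortho-metalation at the ring C–H between fluorine and an ether oxygen, transmetalation to the arylmagnesium bromide (which should not lose fluoride at −40 °C) and copper-catalysed SN2 opening of the glycidate at its CH2 terminus should give the α-hydroxy ester, whose carbinol stereocenter (R, the future C3) comes unchanged from the chiral-pool epoxide because its stereogenic carbon is not attacked.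

Step 3
Reactants: 7 methyl (2R)-3-(2-fluoro-4,6-bis{[4-(benzyloxy)benzyl]oxy}phenyl)-2-hydroxypropanoate
Product: 8 methyl (2R)-2-(benzyloxy)-3-(2-fluoro-4,6-bis{[4-(benzyloxy)benzyl]oxy}phenyl)propanoate
Conditions: BnBr, Ag2O, CH2Cl2, rt, dark
Reagents that add atoms: benzyl bromide, BrCc1ccccc1
Why: Silver-oxide-mediated O-benzylation (Williamson-type without strong base) should protect the α-hydroxy ester without enolization, so the future C3 keeps its configuration and gains the chelating ether needed in step 5.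

Step 4
Reactants: 8 methyl (2R)-2-(benzyloxy)-3-(2-fluoro-4,6-bis{[4-(benzyloxy)benzyl]oxy}phenyl)propanoate
Product: 9 (2R)-2-(benzyloxy)-3-(2-fluoro-4,6-bis{[4-(benzyloxy)benzyl]oxy}phenyl)propanal
Conditions: i-Bu2AlH, CH2Cl2, −78 °C; aq. potassium sodium tartrate
Reagents that add atoms: none
Why: Partial ester reduction by i-Bu2AlH at −78 °C should stop at the chelated aluminium hemiacetal, which gives the α-benzyloxy aldehyde on work-up without epimerization.

Step 5
Reactants: 9 (2R)-2-(benzyloxy)-3-(2-fluoro-4,6-bis{[4-(benzyloxy)benzyl]oxy}phenyl)propanal; 10 [4-(benzyloxy)phenyl]magnesium bromide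
Product: 11 (1R,2R)-2-(benzyloxy)-1-[4-(benzyloxy)phenyl]-3-(2-fluoro-4,6-bis{[4-(benzyloxy)benzyl]oxy}phenyl)propan-1-ol
Conditions: MgBr2·OEt2, CH2Cl2, −78 °C; then 10 (THF solution), −78 °C; H2O
Reagents that add atoms: none
Why: Chelation-controlled (Cram-chelate) Grignard addition, in which magnesium bridges the aldehyde and the α-benzyloxy oxygen and the aryl group enters anti to the CH2Ar substituent, should set the carbinol carbon (the future C2) as R and give the syn mono-protected diol with the C2 hydroxyl free.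

Step 6
Reactants: 11 (1R,2R)-2-(benzyloxy)-1-[4-(benzyloxy)phenyl]-3-(2-fluoro-4,6-bis{[4-(benzyloxy)benzyl]oxy}phenyl)propan-1-ol
Product: 15 (2R,3R)-3-(benzyloxy)-2-[4-(benzyloxy)phenyl]-5,7-bis{[4-(benzyloxy)benzyl]oxy}-8-iodo-3,4-dihydro-2H-chromene, via dilithio species 12 (not isolated), via aryne alkoxide 13 (not isolated), via 8-lithiochromane 14 (not isolated)
Conditions: n-BuLi (1.0 equiv), THF, −78 °C; s-BuLi (1.3 equiv), TMEDA, −78 °C; warm to −30 °C; then I2, −78 °C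
Reagents that add atoms: iodine, I-I
Why: After O-deprotonation, s-BuLi removes the ring proton at C8 (flanked by fluorine and the O7 ether), LiF loss gives the C8–C8a aryne 13, the tethered C2 alkoxide adds to C8a and the resulting C8 aryllithium 14 is iodinated. The closest known reaction type is the anionic benzyne cyclization of a tethered heteroatom nucleophile with electrophilic quench of the new aryllithium. The pyran ring closes by 6-exo-dig attack of the alkoxide on the in-plane aryne orbital at C8a, which forms O1–C8a. No stereocenter is formed; because the C2–O bond is never broken, C2 and C3 are retained and the syn (1R,2R) alcohol maps onto the 2,3-cis (2R,3R) flavan. The step needs lithiation at C8 and not at C6 (secured by the stronger acidifying effect of fluorine over a second ether oxygen), addition at C8a and not at C8 (secured by the tether length and by the inductive effect of O7, which places the carbanion ortho to it), and survival of the C8 anion until iodination (secured by alkyllithium bases that leave only butane and by TMEDA having no N–H bond, so no proton source is present).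

Step 7
Reactants: 16 1-(2,4,6-trihydroxyphenyl)ethan-1-one
Product: 17 1-{2,4,6-tris[(triisopropylsilyl)oxy]phenyl}ethan-1-one
Conditions: i-Pr3SiOTf (3.3 equiv), 2,6-lutidine, CH2Cl2, 0 °C
Reagents that add atoms: triisopropylsilyl trifluoromethanesulfonate (first equivalent), CC(C)[Si](C(C)C)(C(C)C)OS(=O)(=O)C(F)(F)F; triisopropylsilyl trifluoromethanesulfonate (second equivalent), CC(C)[Si](C(C)C)(C(C)C)OS(=O)(=O)C(F)(F)F; triisopropylsilyl trifluoromethanesulfonate (third equivalent), CC(C)[Si](C(C)C)(C(C)C)OS(=O)(=O)C(F)(F)F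
Why: Silylation of each of the three phenols by one molecule of the silyl triflate (2,6-lutidine should not enolize the ketone) gives aryl silyl ethers that offer no C–H bond within reach of the later carbenoid, are poor donors for oxonium ylide formation and are removed by fluoride in step 11.

Step 8
Reactants: 17 1-{2,4,6-tris[(triisopropylsilyl)oxy]phenyl}ethan-1-one
Product: 19 2-diazo-1-{2,4,6-tris[(triisopropylsilyl)oxy]phenyl}ethan-1-one, via trifluoromethyl diketone 18 (not isolated)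
Conditions: LiN(SiMe3)2, THF, −78 °C, CF3CO2CH2CF3; then MsN3, Et3N, H2O, MeCN, rt
Reagents that add atoms: methanesulfonyl azide, CS(=O)(=O)N=[N+]=[N-]
Why: Detrifluoroacetylative diazo transfer (a Regitz-type diazo transfer), in which Claisen trifluoroacetylation of the methyl ketone enolate activates the CH2 group so that the sulfonyl azide delivers N2 with loss of the trifluoroacetyl group, should give the terminal α-diazo ketone.

Step 9
Reactants: 15 (2R,3R)-3-(benzyloxy)-2-[4-(benzyloxy)phenyl]-5,7-bis{[4-(benzyloxy)benzyl]oxy}-8-iodo-3,4-dihydro-2H-chromene; 19 2-diazo-1-{2,4,6-tris[(triisopropylsilyl)oxy]phenyl}ethan-1-one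
Product: 20 2-diazo-2-{(2R,3R)-3-(benzyloxy)-2-[4-(benzyloxy)phenyl]-5,7-bis{[4-(benzyloxy)benzyl]oxy}-3,4-dihydro-2H-chromen-8-yl}-1-{2,4,6-tris[(triisopropylsilyl)oxy]phenyl}ethan-1-one
Conditions: Pd(PPh3)4 (5 mol %), Ag2CO3, Et3N, PhMe, rt
Reagents that add atoms: none
Why: Palladium-catalysed cross-coupling of an aryl iodide with the C–H bond of an acyl diazomethane, which keeps the diazo group under Ag2CO3/Et3N at room temperature, should attach the diazo carbon (the future spiro carbon) to C8.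

Step 10
Reactants: 20 2-diazo-2-{(2R,3R)-3-(benzyloxy)-2-[4-(benzyloxy)phenyl]-5,7-bis{[4-(benzyloxy)benzyl]oxy}-3,4-dihydro-2H-chromen-8-yl}-1-{2,4,6-tris[(triisopropylsilyl)oxy]phenyl}ethan-1-one
Product: 21 {(2R,3R,8S,9R)-3-(benzyloxy)-2,8-bis[4-(benzyloxy)phenyl]-5-{[4-(benzyloxy)benzyl]oxy}-3,4,8,9-tetrahydro-2H-furo[2,3-h]chromen-9-yl}{2,4,6-tris[(triisopropylsilyl)oxy]phenyl}methanone
Conditions: Rh2(R-PTTL)4 [dirhodium tetrakis(N-phthaloyl-(R)-tert-leucinate)] (1 mol %), PhMe, −40 °C → rt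
Reagents that add atoms: none
Why: Rhodium-carbenoid intramolecular 1,5 C–H insertion into the ether-activated benzylic CH2 on O7 (the only C–H in reach, since C2–H lies anti to C8 across O1) should close the dihydrofuran, the chiral carboxylate catalyst setting C(α) (8S here, the spatial arrangement of the target; assumed sense, see remark), while the cis C(spiro)–H centre is of no consequence because it is planarized in step 11.

Step 11
Reactants: 21 {(2R,3R,8S,9R)-3-(benzyloxy)-2,8-bis[4-(benzyloxy)phenyl]-5-{[4-(benzyloxy)benzyl]oxy}-3,4,8,9-tetrahydro-2H-furo[2,3-h]chromen-9-yl}{2,4,6-tris[(triisopropylsilyl)oxy]phenyl}methanone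
Product: 25 (2R,2'R,3'R,8'R)-3'-(benzyloxy)-2',8'-bis[4-(benzyloxy)phenyl]-5'-{[4-(benzyloxy)benzyl]oxy}-4,6-dihydroxy-3',4'-dihydro-2'H,3H,8'H-spiro[[1]benzofuran-2,9'-furo[2,3-h]chromen]-3-one, via potassium enolate 22 (not isolated), via bromo ketone 23 (not isolated), via desilylated bromo ketone 24 (not isolated)
Conditions: KN(SiMe3)2, THF, −78 °C; NBS, −78 °C; then Bu4NF, −78 → 0 °C
Reagents that add atoms: none
Why: Enolate bromination followed by an intramolecular Williamson-type SN2 etherification, in which NBS attacks the enolate on the face anti to the C(α) aryl group (bromine cis to the C(α) hydrogen, so no anti-periplanar hydrogen is available for E2 to the benzofuran) and, after fluoride desilylation, an ortho phenoxide displaces bromide with inversion in a 5-exo-tet closure, should place the benzofuranone oxygen cis and the carbonyl trans to the C(α) aryl group, which is the (R) spiro centre.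

Step 12
Reactants: 25 (2R,2'R,3'R,8'R)-3'-(benzyloxy)-2',8'-bis[4-(benzyloxy)phenyl]-5'-{[4-(benzyloxy)benzyl]oxy}-4,6-dihydroxy-3',4'-dihydro-2'H,3H,8'H-spiro[[1]benzofuran-2,9'-furo[2,3-h]chromen]-3-one
Product: 26 (2R,2'R,3'R,8'R)-3',4,5',6-tetrahydroxy-2',8'-bis(4-hydroxyphenyl)-3',4'-dihydro-2'H,3H,8'H-spiro[[1]benzofuran-2,9'-furo[2,3-h]chromen]-3-one (CNP0228515.2)
Conditions: H2 (1 atm), Pd(OH)2/C, THF/MeOH, rt
Reagents that add atoms: none
Why: Hydrogenolysis of the three benzyl ethers and of the 4-(benzyloxy)benzyl ether at O5 (which leaves as 4-methylphenol) should free all phenols and the C3 hydroxyl, while the hindered cyclic benzylic ether bonds, the tertiary spiro C–O bond and the aryl ketone are expected to persist under these mild conditions.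

Compound list

1 | 5-fluorobenzene-1,3-diol | Oc1cc(O)cc(F)c1 | starting material
2 | 1-(benzyloxy)-4-(chloromethyl)benzene | ClCc1ccc(OCc2ccccc2)cc1 | starting material
3 | 1-fluoro-3,5-bis{[4-(benzyloxy)benzyl]oxy}benzene | Fc1cc(OCc2ccc(OCc3ccccc3)cc2)cc(OCc2ccc(OCc3ccccc3)cc2)c1 | intermediate
4 | methyl (2R)-oxirane-2-carboxylate | COC(=O)[C@H]1CO1 | starting material
5 | (2-fluoro-4,6-bis{[4-(benzyloxy)benzyl]oxy}phenyl)lithium | [Li]c1c(F)cc(OCc2ccc(OCc3ccccc3)cc2)cc1OCc1ccc(OCc2ccccc2)cc1 | intermediate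
6 | (2-fluoro-4,6-bis{[4-(benzyloxy)benzyl]oxy}phenyl)magnesium bromide | Br[Mg]c1c(F)cc(OCc2ccc(OCc3ccccc3)cc2)cc1OCc1ccc(OCc2ccccc2)cc1 | intermediate
7 | methyl (2R)-3-(2-fluoro-4,6-bis{[4-(benzyloxy)benzyl]oxy}phenyl)-2-hydroxypropanoate | COC(=O)[C@H](O)Cc1c(F)cc(OCc2ccc(OCc3ccccc3)cc2)cc1OCc1ccc(OCc2ccccc2)cc1 | intermediate
8 | methyl (2R)-2-(benzyloxy)-3-(2-fluoro-4,6-bis{[4-(benzyloxy)benzyl]oxy}phenyl)propanoate | COC(=O)[C@H](OCc1ccccc1)Cc1c(F)cc(OCc2ccc(OCc3ccccc3)cc2)cc1OCc1ccc(OCc2ccccc2)cc1 | intermediate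
9 | (2R)-2-(benzyloxy)-3-(2-fluoro-4,6-bis{[4-(benzyloxy)benzyl]oxy}phenyl)propanal | O=C[C@H](OCc1ccccc1)Cc1c(F)cc(OCc2ccc(OCc3ccccc3)cc2)cc1OCc1ccc(OCc2ccccc2)cc1 | intermediate
10 | [4-(benzyloxy)phenyl]magnesium bromide | Br[Mg]c1ccc(OCc2ccccc2)cc1 | starting material
11 | (1R,2R)-2-(benzyloxy)-1-[4-(benzyloxy)phenyl]-3-(2-fluoro-4,6-bis{[4-(benzyloxy)benzyl]oxy}phenyl)propan-1-ol | O[C@H](c1ccc(OCc2ccccc2)cc1)[C@H](OCc1ccccc1)Cc1c(F)cc(OCc2ccc(OCc3ccccc3)cc2)cc1OCc1ccc(OCc2ccccc2)cc1 | intermediate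
12 | lithium (1R,2R)-2-(benzyloxy)-1-[4-(benzyloxy)phenyl]-3-(2-fluoro-3-lithio-4,6-bis{[4-(benzyloxy)benzyl]oxy}phenyl)propan-1-olate (lithium on the future C8) | [Li]O[C@H](c1ccc(OCc2ccccc2)cc1)[C@H](OCc1ccccc1)Cc1c(F)c([Li])c(OCc2ccc(OCc3ccccc3)cc2)cc1OCc1ccc(OCc2ccccc2)cc1 | intermediate
13 | lithium (1R,2R)-2-(benzyloxy)-1-[4-(benzyloxy)phenyl]-3-(4,6-bis{[4-(benzyloxy)benzyl]oxy}-2,3-didehydrophenyl)propan-1-olate (C8–C8a aryne) | [Li]O[C@H](c1ccc(OCc2ccccc2)cc1)[C@H](OCc1ccccc1)CC1=C(OCc2ccc(OCc3ccccc3)cc2)C=C(OCc2ccc(OCc3ccccc3)cc2)C#C1 | intermediate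
14 | {(2R,3R)-3-(benzyloxy)-2-[4-(benzyloxy)phenyl]-5,7-bis{[4-(benzyloxy)benzyl]oxy}-3,4-dihydro-2H-chromen-8-yl}lithium | [Li]c1c(OCc2ccc(OCc3ccccc3)cc2)cc(OCc2ccc(OCc3ccccc3)cc2)c2c1O[C@H](c1ccc(OCc3ccccc3)cc1)[C@H](OCc1ccccc1)C2 | intermediate
15 | (2R,3R)-3-(benzyloxy)-2-[4-(benzyloxy)phenyl]-5,7-bis{[4-(benzyloxy)benzyl]oxy}-8-iodo-3,4-dihydro-2H-chromene | Ic1c(OCc2ccc(OCc3ccccc3)cc2)cc(OCc2ccc(OCc3ccccc3)cc2)c2c1O[C@H](c1ccc(OCc3ccccc3)cc1)[C@H](OCc1ccccc1)C2 | intermediate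
16 | 1-(2,4,6-trihydroxyphenyl)ethan-1-one | CC(=O)c1c(O)cc(O)cc1O | starting material
17 | 1-{2,4,6-tris[(triisopropylsilyl)oxy]phenyl}ethan-1-one | CC(=O)c1c(O[Si](C(C)C)(C(C)C)C(C)C)cc(O[Si](C(C)C)(C(C)C)C(C)C)cc1O[Si](C(C)C)(C(C)C)C(C)C | intermediate
18 | 4,4,4-trifluoro-1-{2,4,6-tris[(triisopropylsilyl)oxy]phenyl}butane-1,3-dione | FC(F)(F)C(=O)CC(=O)c1c(O[Si](C(C)C)(C(C)C)C(C)C)cc(O[Si](C(C)C)(C(C)C)C(C)C)cc1O[Si](C(C)C)(C(C)C)C(C)C | intermediate
19 | 2-diazo-1-{2,4,6-tris[(triisopropylsilyl)oxy]phenyl}ethan-1-one | [N-]=[N+]=CC(=O)c1c(O[Si](C(C)C)(C(C)C)C(C)C)cc(O[Si](C(C)C)(C(C)C)C(C)C)cc1O[Si](C(C)C)(C(C)C)C(C)C | intermediate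
20 | 2-diazo-2-{(2R,3R)-3-(benzyloxy)-2-[4-(benzyloxy)phenyl]-5,7-bis{[4-(benzyloxy)benzyl]oxy}-3,4-dihydro-2H-chromen-8-yl}-1-{2,4,6-tris[(triisopropylsilyl)oxy]phenyl}ethan-1-one | [N-]=[N+]=C(C(=O)c1c(O[Si](C(C)C)(C(C)C)C(C)C)cc(O[Si](C(C)C)(C(C)C)C(C)C)cc1O[Si](C(C)C)(C(C)C)C(C)C)c1c(OCc2ccc(OCc3ccccc3)cc2)cc(OCc2ccc(OCc3ccccc3)cc2)c2c1O[C@H](c1ccc(OCc3ccccc3)cc1)[C@H](OCc1ccccc1)C2 | intermediate
21 | {(2R,3R,8S,9R)-3-(benzyloxy)-2,8-bis[4-(benzyloxy)phenyl]-5-{[4-(benzyloxy)benzyl]oxy}-3,4,8,9-tetrahydro-2H-furo[2,3-h]chromen-9-yl}{2,4,6-tris[(triisopropylsilyl)oxy]phenyl}methanone (8-aryl and 9-aroyl cis) | O=C(c1c(O[Si](C(C)C)(C(C)C)C(C)C)cc(O[Si](C(C)C)(C(C)C)C(C)C)cc1O[Si](C(C)C)(C(C)C)C(C)C)[C@H]1[C@@H](c2ccc(OCc3ccccc3)cc2)Oc2cc(OCc3ccc(OCc4ccccc4)cc3)c3c(c21)O[C@H](c1ccc(OCc2ccccc2)cc1)[C@H](OCc1ccccc1)C3 | intermediate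
22 | potassium enolate of 21 (C9=C(OK)aryl; C8 unchanged) | [K]OC(c1c(O[Si](C(C)C)(C(C)C)C(C)C)cc(O[Si](C(C)C)(C(C)C)C(C)C)cc1O[Si](C(C)C)(C(C)C)C(C)C)=C1[C@@H](c2ccc(OCc3ccccc3)cc2)Oc2cc(OCc3ccc(OCc4ccccc4)cc3)c3c(c21)O[C@H](c1ccc(OCc2ccccc2)cc1)[C@H](OCc1ccccc1)C3 | intermediate
23 | {(2R,3R,8R,9S)-3-(benzyloxy)-2,8-bis[4-(benzyloxy)phenyl]-5-{[4-(benzyloxy)benzyl]oxy}-9-bromo-3,4,8,9-tetrahydro-2H-furo[2,3-h]chromen-9-yl}{2,4,6-tris[(triisopropylsilyl)oxy]phenyl}methanone (bromine trans to the 8-aryl group) | O=C(c1c(O[Si](C(C)C)(C(C)C)C(C)C)cc(O[Si](C(C)C)(C(C)C)C(C)C)cc1O[Si](C(C)C)(C(C)C)C(C)C)[C@@]1(Br)[C@@H](c2ccc(OCc3ccccc3)cc2)Oc2cc(OCc3ccc(OCc4ccccc4)cc3)c3c(c21)O[C@H](c1ccc(OCc2ccccc2)cc1)[C@H](OCc1ccccc1)C3 | intermediate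
24 | {(2R,3R,8R,9S)-3-(benzyloxy)-2,8-bis[4-(benzyloxy)phenyl]-5-{[4-(benzyloxy)benzyl]oxy}-9-bromo-3,4,8,9-tetrahydro-2H-furo[2,3-h]chromen-9-yl}(2,4,6-trihydroxyphenyl)methanone (present as its phenoxide) | O=C(c1c(O)cc(O)cc1O)[C@@]1(Br)[C@@H](c2ccc(OCc3ccccc3)cc2)Oc2cc(OCc3ccc(OCc4ccccc4)cc3)c3c(c21)O[C@H](c1ccc(OCc2ccccc2)cc1)[C@H](OCc1ccccc1)C3 | intermediate
25 | (2R,2'R,3'R,8'R)-3'-(benzyloxy)-2',8'-bis[4-(benzyloxy)phenyl]-5'-{[4-(benzyloxy)benzyl]oxy}-4,6-dihydroxy-3',4'-dihydro-2'H,3H,8'H-spiro[[1]benzofuran-2,9'-furo[2,3-h]chromen]-3-one | O=C1c2c(O)cc(O)cc2O[C@@]12c1c(cc(OCc4ccc(OCc5ccccc5)cc4)c3c1O[C@H](c1ccc(OCc4ccccc4)cc1)[C@H](OCc1ccccc1)C3)O[C@@H]2c1ccc(OCc2ccccc2)cc1 | intermediate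
26 | (2R,2'R,3'R,8'R)-3',4,5',6-tetrahydroxy-2',8'-bis(4-hydroxyphenyl)-3',4'-dihydro-2'H,3H,8'H-spiro[[1]benzofuran-2,9'-furo[2,3-h]chromen]-3-one (CNP0228515.2) | O=C1c2c(O)cc(O)cc2O[C@@]12c1c(cc(O)c3c1O[C@H](c1ccc(O)cc1)[C@H](O)C3)O[C@@H]2c1ccc(O)cc1 | target

Total step count: 12
Longest linear sequence: 10 steps (steps 1–6 and 9–12); steps 7–8 prepare the diazoketone 19.

Steps most likely to fail

Step 6 (key step). Metalation may take place at the wrong site (C6 between the two ether oxygens, or a benzylic OCH2 followed by Wittig rearrangement), or the lithium alkoxide may add to the aryne too slowly to outrun capture of the aryne by alkyllithium. The fallback sets out from 11 and comes back at 15. Heating 11 with KOt-Bu in DMSO at 60–80 °C should close the pyran ring by direct addition–elimination (SNAr) of the potassium alkoxide at the fluorine-bearing carbon, whose two meta ether groups do not donate into it, to give (2R,3R)-3-(benzyloxy)-2-[4-(benzyloxy)phenyl]-5,7-bis{[4-(benzyloxy)benzyl]oxy}-3,4-dihydro-2H-chromene F1. Electrophilic iodination of F1 with N-iodosuccinimide in MeCN/CH2Cl2 at 0 °C, which in 5,7-dialkoxychromanes should favour C8 over C6, then gives 15.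

Step 11. The tertiary, electron-rich benzylic bromide may ionize before it is displaced, which would cost facial control at the spiro carbon or lead by proton loss to the aromatic benzofuran; a silyl group may also migrate from an ortho oxygen to the enolate oxygen before bromination. The fallback sets out from 21 and comes back at 25. Bu4NF in THF at 0 °C removes the silyl groups to give {(2R,3R,8S,9R)-3-(benzyloxy)-2,8-bis[4-(benzyloxy)phenyl]-5-{[4-(benzyloxy)benzyl]oxy}-3,4,8,9-tetrahydro-2H-furo[2,3-h]chromen-9-yl}(2,4,6-trihydroxyphenyl)methanone F2. Catalytic Bu4NI with t-BuOOH in EtOAc at rt (ammonium hypoiodite-catalysed oxidative cycloetherification of a ketophenol) should then iodinate the ketone α-carbon anti to the neighbouring aryl group at low stationary concentration, and the ortho phenol closes by the same invertive displacement to give 25. If the phenol oxygen were iodinated first and the enol attacked it, the other spiro epimer would result.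

Step 10. The carbenoid from an aryl diazoketone with two ortho oxygen substituents may show poor facial discrimination, or be diverted into oxonium ylide formation at a silyl ether oxygen or into Wolff rearrangement. The fallback sets out from 15 and comes back at 21. Coupling of 15 with methyl diazoacetate (Pd(PPh3)4, Ag2CO3, Et3N, PhMe, rt) gives methyl 2-diazo-2-{(2R,3R)-3-(benzyloxy)-2-[4-(benzyloxy)phenyl]-5,7-bis{[4-(benzyloxy)benzyl]oxy}-3,4-dihydro-2H-chromen-8-yl}acetate F3, an aryldiazoacetate, the substrate class on which enantioselective insertion into an ortho benzyloxy group is established. Rh2(R-PTTL)4 in PhMe at −60 °C should give methyl (2R,3R,8S,9R)-3-(benzyloxy)-2,8-bis[4-(benzyloxy)phenyl]-5-{[4-(benzyloxy)benzyl]oxy}-3,4,8,9-tetrahydro-2H-furo[2,3-h]chromene-9-carboxylate F4. MeNHOMe·HCl with i-PrMgCl converts it into (2R,3R,8S,9R)-3-(benzyloxy)-2,8-bis[4-(benzyloxy)phenyl]-5-{[4-(benzyloxy)benzyl]oxy}-N-methoxy-N-methyl-3,4,8,9-tetrahydro-2H-furo[2,3-h]chromene-9-carboxamide F5. Silylation of 2-bromobenzene-1,3,5-triol with i-Pr3SiOTf gives 2-bromo-1,3,5-tris[(triisopropylsilyl)oxy]benzene F6; bromine–lithium exchange with t-BuLi gives {2,4,6-tris[(triisopropylsilyl)oxy]phenyl}lithium F7, which adds to F5 to give ketone 21. Epimerization at C9 on the way is harmless because that centre is planarized in step 11.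

Further compounds

F1 | step 6 | (2R,3R)-3-(benzyloxy)-2-[4-(benzyloxy)phenyl]-5,7-bis{[4-(benzyloxy)benzyl]oxy}-3,4-dihydro-2H-chromene | c1c(OCc2ccc(OCc3ccccc3)cc2)cc(OCc2ccc(OCc3ccccc3)cc2)c2c1O[C@H](c1ccc(OCc3ccccc3)cc1)[C@H](OCc1ccccc1)C2
F2 | step 11 | {(2R,3R,8S,9R)-3-(benzyloxy)-2,8-bis[4-(benzyloxy)phenyl]-5-{[4-(benzyloxy)benzyl]oxy}-3,4,8,9-tetrahydro-2H-furo[2,3-h]chromen-9-yl}(2,4,6-trihydroxyphenyl)methanone | O=C(c1c(O)cc(O)cc1O)[C@H]1[C@@H](c2ccc(OCc3ccccc3)cc2)Oc2cc(OCc3ccc(OCc4ccccc4)cc3)c3c(c21)O[C@H](c1ccc(OCc2ccccc2)cc1)[C@H](OCc1ccccc1)C3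
F3 | step 10 | methyl 2-diazo-2-{(2R,3R)-3-(benzyloxy)-2-[4-(benzyloxy)phenyl]-5,7-bis{[4-(benzyloxy)benzyl]oxy}-3,4-dihydro-2H-chromen-8-yl}acetate | COC(=O)C(=[N+]=[N-])c1c(OCc2ccc(OCc3ccccc3)cc2)cc(OCc2ccc(OCc3ccccc3)cc2)c2c1O[C@H](c1ccc(OCc3ccccc3)cc1)[C@H](OCc1ccccc1)C2
F4 | step 10 | methyl (2R,3R,8S,9R)-3-(benzyloxy)-2,8-bis[4-(benzyloxy)phenyl]-5-{[4-(benzyloxy)benzyl]oxy}-3,4,8,9-tetrahydro-2H-furo[2,3-h]chromene-9-carboxylate | COC(=O)[C@H]1[C@@H](c2ccc(OCc3ccccc3)cc2)Oc2cc(OCc3ccc(OCc4ccccc4)cc3)c3c(c21)O[C@H](c1ccc(OCc2ccccc2)cc1)[C@H](OCc1ccccc1)C3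
F5 | step 10 | (2R,3R,8S,9R)-3-(benzyloxy)-2,8-bis[4-(benzyloxy)phenyl]-5-{[4-(benzyloxy)benzyl]oxy}-N-methoxy-N-methyl-3,4,8,9-tetrahydro-2H-furo[2,3-h]chromene-9-carboxamide | CON(C)C(=O)[C@H]1[C@@H](c2ccc(OCc3ccccc3)cc2)Oc2cc(OCc3ccc(OCc4ccccc4)cc3)c3c(c21)O[C@H](c1ccc(OCc2ccccc2)cc1)[C@H](OCc1ccccc1)C3
F6 | step 10 | 2-bromo-1,3,5-tris[(triisopropylsilyl)oxy]benzene | Brc1c(O[Si](C(C)C)(C(C)C)C(C)C)cc(O[Si](C(C)C)(C(C)C)C(C)C)cc1O[Si](C(C)C)(C(C)C)C(C)C
F7 | step 10 | {2,4,6-tris[(triisopropylsilyl)oxy]phenyl}lithium | [Li]c1c(O[Si](C(C)C)(C(C)C)C(C)C)cc(O[Si](C(C)C)(C(C)C)C(C)C)cc1O[Si](C(C)C)(C(C)C)C(C)C
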